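**Retrosynthetic overview**
1. The 14-membered carbocycle is closed last, at C3–C4, by a proposed chiral-carbene/nickel reductive ynal macrocyclisation that also sets the C3 carbinol and the 4E olefin.
2. The seco-ynal comes from an Evans–Tishchenko reduction (sets C9 anti to C11 and installs the C11 acetate) of a β-hydroxy Z-enone, itself made by Nozaki–Hiyama–Kishi coupling (C8–C9) of a lactone aldehyde with a C4–C8 (Z)-iodo-enyne.
3. The α-methylene ε-lactone is the first ring formed: the C16 acrylic acid opens an (11R,12R)-epoxide at C12 with inversion (7-exo); the epoxide comes from Shi epoxidation of an 11E olefin built by carboalumination and ethylene oxide opening.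
4. C1 and carbons C1–C3 and C11–C17 come from (S)-limonene by oxidative ring cleavage; the iodo-enyne comes from but-2-yn-1-ol and propynylmagnesium bromide.
5. Ring order: ε-lactone (step 11), then the macrocycle (step 21).

Assumption: locants follow cembrane numbering (C1 = ring CH carrying C15; C16 = lactone carbonyl; C17 = exocyclic CH2; methyls on C4, C8, C12), and the imidazolinium salt of step 21 is a separately prepared catalyst precursor, not counted as a route step.

**Route**

Step 1
Reactants: 1 (S)-(−)-limonene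
Product: 2 (4S)-limonene 1,2-oxide (cis/trans mixture at the epoxide)
Conditions: mCPBA (1.0 equiv), CH2Cl2, 0 °C
Reagents that add atoms: mCPBA (3-chloroperoxybenzoic acid), OOC(=O)c1cccc(Cl)c1
Why: Prilezhaev epoxidation is much faster at the trisubstituted ring olefin than at the isopropenyl group, the epoxide configuration is irrelevant because both carbons become carbonyls next, and the future C1 stereocentre comes unchanged from the chiral pool.

Step 2
Reactants: 2 (4S)-limonene 1,2-oxide
Product: 4 (3S)-6-oxo-3-(prop-1-en-2-yl)heptanal, via limonene-1,2-diol 3 (not isolated)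
Conditions: H5IO6, THF/H2O, 0 °C to rt
Reagents that add atoms: water, O
Why: Acidic epoxide hydrolysis followed by Malaprade glycol cleavage opens the ring to the keto aldehyde without touching the stereocentre or the isopropenyl group.

Step 3
Reactants: 4 (3S)-6-oxo-3-(prop-1-en-2-yl)heptanal
Product: 5 (5S)-7-hydroxy-5-(prop-1-en-2-yl)heptan-2-one
Conditions: NaBH4 (0.3 equiv), CH2Cl2/EtOH, −78 °C; aq. HCl quench
Reagents that add atoms: none
Why: Chemoselective borohydride reduction, since at −78 °C with substoichiometric NaBH4 the aldehyde reacts far faster than the methyl ketone.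

Step 4
Reactants: 5 (5S)-7-hydroxy-5-(prop-1-en-2-yl)heptan-2-one
Product: 6 (5S)-7-[(tert-butyldiphenylsilyl)oxy]-5-(prop-1-en-2-yl)heptan-2-one
Conditions: TBDPSCl, imidazole, DMF, rt
Reagents that add atoms: tert-butyldiphenylsilyl chloride, CC(C)(C)[Si](Cl)(c1ccccc1)c1ccccc1
Why: Standard silylation of the primary alcohol with a group that survives amide bases, AlMe3, mild acid and the later selective cleavage of a primary TBS ether.

Step 5
Reactants: 6 (5S)-7-[(tert-butyldiphenylsilyl)oxy]-5-(prop-1-en-2-yl)heptan-2-one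
Product: 8 tert-butyl{[(3S)-3-(prop-1-en-2-yl)hept-6-yn-1-yl]oxy}diphenylsilane, via enol phosphate 7 (not isolated)
Conditions: LiN(i-Pr)2 (1.05 equiv), THF, −78 °C; ClP(O)(OEt)2, −78 °C to rt; then LiN(i-Pr)2 (2.3 equiv), −78 °C to rt
Reagents that add atoms: none
Why: Negishi alkyne synthesis, in which kinetic deprotonation at the methyl group gives the terminal enol phosphate and base-induced elimination delivers the terminal alkyne (the old ketone methyl becomes C11).

Step 6
Reactants: 8 tert-butyl{[(3S)-3-(prop-1-en-2-yl)hept-6-yn-1-yl]oxy}diphenylsilane; 9 ethylene oxide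
Product: 12 (3E,7S)-9-[(tert-butyldiphenylsilyl)oxy]-4-methyl-7-(prop-1-en-2-yl)non-3-en-1-ol, via alkenylalane 10 (not isolated), via lithium alanate 11 (not isolated)
Conditions: AlMe3 (2.5 equiv), Cp2ZrCl2 (20 mol %), CH2Cl2, 0 °C to rt; evaporate; n-BuLi, hexane/THF, −78 °C; ethylene oxide, −78 to 0 °C; aq. HCl
Reagents that add atoms: trimethylaluminium, C[Al](C)C
Why: Negishi zirconium-catalysed carboalumination adds methyl and aluminium syn across the terminal alkyne (methyl to the internal carbon), which fixes the 11E trisubstituted olefin, and the derived alanate opens ethylene oxide with retention to append C10 and C9.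

Step 7
Reactants: 12 (3E,7S)-9-[(tert-butyldiphenylsilyl)oxy]-4-methyl-7-(prop-1-en-2-yl)non-3-en-1-ol
Product: 13 (3E,7S)-1-[(tert-butyldimethylsilyl)oxy]-9-[(tert-butyldiphenylsilyl)oxy]-4-methyl-7-(prop-1-en-2-yl)non-3-ene
Conditions: TBSCl, imidazole, CH2Cl2, rt
Reagents that add atoms: tert-butyldimethylsilyl chloride, CC(C)(C)[Si](C)(C)Cl
Why: Standard silylation masks the C9 hydroxyl so it cannot open the coming epoxide, with a group that can later be removed in the presence of the TBDPS ether.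

Step 8
Reactants: 13 (3E,7S)-1-[(tert-butyldimethylsilyl)oxy]-9-[(tert-butyldiphenylsilyl)oxy]-4-methyl-7-(prop-1-en-2-yl)non-3-ene
Product: 14 tert-butyl{2-[(2R,3R)-3-methyl-3-{(3S)-5-[(tert-butyldiphenylsilyl)oxy]-3-(prop-1-en-2-yl)pentyl}oxiran-2-yl]ethoxy}dimethylsilane
Conditions: D-fructose-derived Shi ketone (1,2:4,5-di-O-isopropylidene-β-D-erythro-2,3-hexodiulo-2,6-pyranose, 30 mol %), KHSO5 (as Oxone), K2CO3, Bu4NHSO4 (cat.), MeCN/CH2(OMe)2/aq. Na2B4O7 buffer, 0 °C
Reagents that add atoms: potassium peroxymonosulfate, [K+].[O-]S(=O)(=O)OO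
Why: Shi asymmetric epoxidation, in which the chiral dioxirane attacks the trans-trisubstituted olefin through the spiro transition state to give the (11R,12R)-epoxide under reagent control while the 1,1-disubstituted isopropenyl group reacts only slowly.

Step 9
Reactants: 14 (11R,12R)-epoxide
Product: 16 enal (14 with the isopropenyl CH3 oxidised to CHO), via allylic alcohol 15 (not isolated)
Conditions: SeO2 (0.3 equiv), t-BuOOH, CH2Cl2, 0 °C to rt; then MnO2, CH2Cl2, rt
Reagents that add atoms: selenium dioxide (oxygen transfer), O=[Se]=O; tert-butyl hydroperoxide (terminal oxidant), CC(C)(C)OO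
Why: Selenium dioxide allylic oxidation (ene reaction then [2,3]-sigmatropic shift) hydroxylates the methyl group of the only remaining olefin, and MnO2 converges the alcohol/enal mixture to the 2-substituted acrolein.

Step 10
Reactants: 16 enal
Product: 17 epoxy acrylic acid (14 with the isopropenyl CH3 oxidised to CO2H)
Conditions: NaClO2, NaH2PO4, 2-methyl-2-butene, t-BuOH/H2O, 0 °C
Reagents that add atoms: sodium chlorite, [Na+].[O-]Cl=O
Why: Pinnick oxidation converts the enal to the acrylic acid under buffered conditions that leave the epoxide and both silyl ethers intact.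

Step 11
Reactants: 17 epoxy acrylic acid
Product: 19 (4S,7S)-4-{2-[(tert-butyldiphenylsilyl)oxy]ethyl}-7-[(1R)-1,3-dihydroxypropyl]-7-methyl-3-methylideneoxepan-2-one, via silyl lactone 18 (not isolated)
Conditions: 10-camphorsulfonic acid (10 mol %), CH2Cl2, 0 °C to rt; then MeOH, 0 °C
Reagents that add atoms: none
Why: Brønsted-acid-catalysed intramolecular epoxide opening, in which the carboxylic acid attacks the tertiary C12 in a 7-exo mode with inversion (setting 12S and leaving the 11R oxygen in place), after which acidic methanolysis removes only the primary TBS ether.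

Step 12
Reactants: 19 lactone diol
Product: 20 (4S,7S)-4-{2-[(tert-butyldiphenylsilyl)oxy]ethyl}-7-[(1R)-1-hydroxy-3-oxopropyl]-7-methyl-3-methylideneoxepan-2-one
Conditions: TEMPO (2,2,6,6-tetramethylpiperidin-1-oxyl, 10 mol %), PhI(OAc)2, CH2Cl2, rt
Reagents that add atoms: none
Why: Oxoammonium (TEMPO/PhI(OAc)2) oxidation is selective for the primary C9 alcohol over the hindered secondary C11 alcohol and gives the β-hydroxy aldehyde without over-oxidation.

Step 13
Reactants: 21 but-2-yn-1-ol
Product: 23 (Z)-3-iodobut-2-en-1-ol, via cyclic alanate 22 (not isolated)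
Conditions: NaAlH2(OCH2CH2OMe)2, THF, 0 °C to rt; then I2, −78 to 0 °C
Reagents that add atoms: iodine, II
Why: Hydroxyl-directed trans-hydroalumination of the propargylic alcohol places aluminium on C3 cis to the CH2O group, and iodinolysis with retention gives the (Z)-iodide that becomes the 7Z olefin.

Step 14
Reactants: 23 (Z)-3-iodobut-2-en-1-ol
Product: 24 (Z)-1-bromo-3-iodobut-2-ene
Conditions: CBr4, PPh3, CH2Cl2, 0 °C
Reagents that add atoms: carbon tetrabromide, BrC(Br)(Br)Br
Why: Appel bromination converts the allylic alcohol to the primary bromide without touching the vinyl iodide or the olefin geometry.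

Step 15
Reactants: 24 (Z)-1-bromo-3-iodobut-2-ene; 25 prop-1-yn-1-ylmagnesium bromide
Product: 26 (Z)-2-iodohept-2-en-5-yne
Conditions: CuI (10 mol %), THF, −20 °C to rt
Reagents that add atoms: none
Why: Copper-catalysed SN2 alkynylation of the primary allylic bromide gives the skipped enyne, the vinyl iodide being inert in the absence of palladium or nickel.

Step 16
Reactants: 20 lactone β-hydroxy aldehyde; 26 (Z)-2-iodohept-2-en-5-yne
Product: 27 (4S,7S)-4-{2-[(tert-butyldiphenylsilyl)oxy]ethyl}-7-[(1R,4Z)-1,3-dihydroxy-4-methylnon-4-en-7-yn-1-yl]-7-methyl-3-methylideneoxepan-2-one (C9 epimer mixture)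
Conditions: CrCl2 (6 equiv), NiCl2 (1 mol %), DMSO/THF, rt
Reagents that add atoms: none
Why: Nozaki–Hiyama–Kishi coupling, in which zerovalent nickel activates the vinyl iodide and transmetalation to chromium gives an alkenylchromium species that adds only to the aldehyde with retention of the Z geometry; the C9 epimers are inconsequential because C9 is oxidised next.

Step 17
Reactants: 27 diol (C9 epimers)
Product: 28 (4S,7S)-4-{2-[(tert-butyldiphenylsilyl)oxy]ethyl}-7-[(1R,4Z)-1-hydroxy-4-methyl-3-oxonon-4-en-7-yn-1-yl]-7-methyl-3-methylideneoxepan-2-one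
Conditions: MnO2, CH2Cl2, rt
Reagents that add atoms: none
Why: MnO2 oxidises only the allylic C9 alcohol under neutral conditions, giving the β-hydroxy Z-enone with the C11 hydroxyl untouched.

Step 18
Reactants: 28 β-hydroxy Z-enone
Product: 29 (4S,7S)-7-[(1R,3R,4Z)-1-acetoxy-3-hydroxy-4-methylnon-4-en-7-yn-1-yl]-4-{2-[(tert-butyldiphenylsilyl)oxy]ethyl}-7-methyl-3-methylideneoxepan-2-one
Conditions: SmI2 (30 mol %, premixed with MeCHO), MeCHO (8 equiv), THF, −10 °C
Reagents that add atoms: acetaldehyde, CC=O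
Why: Evans–Tishchenko reduction, in which the hemiacetal formed from the C11 hydroxyl and acetaldehyde on trivalent samarium delivers hydride intramolecularly through a chair six-membered transition state, giving the 1,3-anti (9R) alcohol while the C11 oxygen becomes the acetate in the same event.

Step 19
Reactants: 29 acetate silyl ether
Product: 30 (4S,7S)-7-[(1R,3R,4Z)-1-acetoxy-3-hydroxy-4-methylnon-4-en-7-yn-1-yl]-4-(2-hydroxyethyl)-7-methyl-3-methylideneoxepan-2-one
Conditions: HF·pyridine, pyridine, THF, 0 °C to rt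
Reagents that add atoms: none
Why: Fluoride-mediated desilylation under buffered conditions removes the TBDPS group while sparing the acetate, the lactone and the skipped enyne.

Step 20
Reactants: 30 diol
Product: 31 2-{(4S,7S)-7-[(1R,3R,4Z)-1-acetoxy-3-hydroxy-4-methylnon-4-en-7-yn-1-yl]-7-methyl-3-methylidene-2-oxooxepan-4-yl}acetaldehyde (seco-ynal)
Conditions: TEMPO (10 mol %), PhI(OAc)2, CH2Cl2, rt
Reagents that add atoms: none
Why: Oxoammonium (TEMPO/PhI(OAc)2) oxidation converts the primary C3 alcohol to the aldehyde faster than it touches the hindered secondary allylic C9 alcohol.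

Step 21
Reactants: 31 seco-ynal
Product: 33 target, (1S,3R,4E,7Z,9R,11R,12S)-11-acetoxy-3,9-dihydroxycembra-4,7,15(17)-trien-16,12-olide, via silyl ether 32 (not isolated)
Conditions: Ni(cod)2 (20 mol %), trans-1,3-bis(2-cyclohexylphenyl)-4,5-diphenyl-4,5-dihydroimidazolium tetrafluoroborate (22 mol %, the enantiomer that furnishes 3R), KOt-Bu (20 mol %), Et3SiH (3 equiv), THF, syringe-pump addition of 31 (2 mM final), rt; then HF·pyridine, pyridine, THF, 0 °C
Reagents that add atoms: none
Why: Proposed new method: a catalyst-controlled asymmetric nickel-catalysed reductive macrocyclisation of an ynal, in which zerovalent nickel carrying a C2-symmetric N-heterocyclic carbene binds aldehyde and methyl alkyne, oxidative cyclisation forms the C3–C4 bond at the methyl-bearing alkyne carbon (small substituent next to the new bond, tether on the nickel-bound carbon, giving the endocyclic 14-membered ring), the chiral pocket of the carbene selects one aldehyde face and so the 3R carbinol, and σ-bond metathesis with Et3SiH followed by C–H reductive elimination delivers H and C3 cis across the alkyne (4E olefin) as the silyl ether that HF·pyridine cleaves; the closest known reactions are the achiral nickel/carbene/silane reductive macrocyclisations of ynals and the intermolecular enantioselective aldehyde–alkyne reductive coupling with chiral carbene ligands, neither shown as a ligand-controlled macrocyclisation on a skipped enyne bearing a free alcohol and an α-methylene lactone.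

**Compound list**

1 | (S)-(−)-limonene | CC1=CC[C@H](CC1)C(C)=C | starting material
2 | (4S)-limonene 1,2-oxide, cis/trans mixture | CC12OC1C[C@H](CC2)C(C)=C | intermediate
3 | (4S)-limonene-1,2-diol (diastereomer mixture, not isolated) | CC1(O)C(O)C[C@H](CC1)C(C)=C | intermediate
4 | (3S)-6-oxo-3-(prop-1-en-2-yl)heptanal | CC(=O)CC[C@@H](CC=O)C(C)=C | intermediate
5 | (5S)-7-hydroxy-5-(prop-1-en-2-yl)heptan-2-one | CC(=O)CC[C@@H](CCO)C(C)=C | intermediate
6 | (5S)-7-[(tert-butyldiphenylsilyl)oxy]-5-(prop-1-en-2-yl)heptan-2-one | CC(=O)CC[C@@H](CCO[Si](c1ccccc1)(c1ccccc1)C(C)(C)C)C(C)=C | intermediate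
7 | diethyl (5S)-7-[(tert-butyldiphenylsilyl)oxy]-5-(prop-1-en-2-yl)hept-1-en-2-yl phosphate (not isolated) | C=C(OP(=O)(OCC)OCC)CC[C@@H](CCO[Si](c1ccccc1)(c1ccccc1)C(C)(C)C)C(C)=C | intermediate
8 | tert-butyl{[(3S)-3-(prop-1-en-2-yl)hept-6-yn-1-yl]oxy}diphenylsilane | C#CCC[C@@H](CCO[Si](c1ccccc1)(c1ccccc1)C(C)(C)C)C(C)=C | intermediate
9 | ethylene oxide | C1CO1 | starting material
10 | dimethyl[(1E,5S)-7-[(tert-butyldiphenylsilyl)oxy]-2-methyl-5-(prop-1-en-2-yl)hept-1-en-1-yl]alane (not isolated) | C[Al](C)/C=C(\C)CC[C@@H](CCO[Si](c1ccccc1)(c1ccccc1)C(C)(C)C)C(C)=C | intermediate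
11 | lithium butyl(dimethyl)[(1E,5S)-7-[(tert-butyldiphenylsilyl)oxy]-2-methyl-5-(prop-1-en-2-yl)hept-1-en-1-yl]alanate (not isolated) | [Li+].CCCC[Al-](C)(C)/C=C(\C)CC[C@@H](CCO[Si](c1ccccc1)(c1ccccc1)C(C)(C)C)C(C)=C | intermediate
12 | (3E,7S)-9-[(tert-butyldiphenylsilyl)oxy]-4-methyl-7-(prop-1-en-2-yl)non-3-en-1-ol | OCC/C=C(\C)CC[C@@H](CCO[Si](c1ccccc1)(c1ccccc1)C(C)(C)C)C(C)=C | intermediate
13 | (3E,7S)-1-[(tert-butyldimethylsilyl)oxy]-9-[(tert-butyldiphenylsilyl)oxy]-4-methyl-7-(prop-1-en-2-yl)non-3-ene | CC(C)(C)[Si](C)(C)OCC/C=C(\C)CC[C@@H](CCO[Si](c1ccccc1)(c1ccccc1)C(C)(C)C)C(C)=C | intermediate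
14 | tert-butyl{2-[(2R,3R)-3-methyl-3-{(3S)-5-[(tert-butyldiphenylsilyl)oxy]-3-(prop-1-en-2-yl)pentyl}oxiran-2-yl]ethoxy}dimethylsilane, the (1S,11R,12R)-epoxide | CC(C)(C)[Si](C)(C)OCC[C@H]1O[C@]1(C)CC[C@@H](CCO[Si](c2ccccc2)(c2ccccc2)C(C)(C)C)C(C)=C | intermediate
15 | allylic alcohol: 14 with the isopropenyl CH3 replaced by CH2OH (2-substituted prop-2-en-1-ol; 1S,11R,12R; not isolated) | CC(C)(C)[Si](C)(C)OCC[C@H]1O[C@]1(C)CC[C@@H](CCO[Si](c2ccccc2)(c2ccccc2)C(C)(C)C)C(CO)=C | intermediate
16 | enal: 14 with the isopropenyl CH3 replaced by CHO (2-substituted acrolein; 1S,11R,12R) | CC(C)(C)[Si](C)(C)OCC[C@H]1O[C@]1(C)CC[C@@H](CCO[Si](c2ccccc2)(c2ccccc2)C(C)(C)C)C(C=O)=C | intermediate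
17 | epoxy acrylic acid: 14 with the isopropenyl CH3 replaced by CO2H (1S,11R,12R) | CC(C)(C)[Si](C)(C)OCC[C@H]1O[C@]1(C)CC[C@@H](CCO[Si](c2ccccc2)(c2ccccc2)C(C)(C)C)C(C(=O)O)=C | intermediate
18 | (4S,7S)-7-{(1R)-3-[(tert-butyldimethylsilyl)oxy]-1-hydroxypropyl}-4-{2-[(tert-butyldiphenylsilyl)oxy]ethyl}-7-methyl-3-methylideneoxepan-2-one (not isolated) | C=C1C(=O)O[C@](C)([C@H](O)CCO[Si](C)(C)C(C)(C)C)CC[C@H]1CCO[Si](c2ccccc2)(c2ccccc2)C(C)(C)C | intermediate
19 | (4S,7S)-4-{2-[(tert-butyldiphenylsilyl)oxy]ethyl}-7-[(1R)-1,3-dihydroxypropyl]-7-methyl-3-methylideneoxepan-2-one | C=C1C(=O)O[C@](C)([C@H](O)CCO)CC[C@H]1CCO[Si](c2ccccc2)(c2ccccc2)C(C)(C)C | intermediate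
20 | (4S,7S)-4-{2-[(tert-butyldiphenylsilyl)oxy]ethyl}-7-[(1R)-1-hydroxy-3-oxopropyl]-7-methyl-3-methylideneoxepan-2-one | C=C1C(=O)O[C@](C)([C@H](O)CC=O)CC[C@H]1CCO[Si](c2ccccc2)(c2ccccc2)C(C)(C)C | intermediate
21 | but-2-yn-1-ol | CC#CCO | starting material
22 | sodium 2,2-bis(2-methoxyethoxy)-3-methyl-2,5-dihydro-1,2-oxaaluminol-2-uide, the cyclic vinylalanate (not isolated) | [Na+].COCCO[Al-]1(OCCOC)OCC=C1C | intermediate
23 | (Z)-3-iodobut-2-en-1-ol | OC/C=C(/C)I | intermediate
24 | (Z)-1-bromo-3-iodobut-2-ene | BrC/C=C(/C)I | intermediate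
25 | prop-1-yn-1-ylmagnesium bromide | CC#C[Mg]Br | starting material
26 | (Z)-2-iodohept-2-en-5-yne | CC#CC/C=C(/C)I | intermediate
27 | (4S,7S)-4-{2-[(tert-butyldiphenylsilyl)oxy]ethyl}-7-[(1R,4Z)-1,3-dihydroxy-4-methylnon-4-en-7-yn-1-yl]-7-methyl-3-methylideneoxepan-2-one, C9 epimer mixture | C=C1C(=O)O[C@](C)([C@H](O)CC(O)/C(C)=C\CC#CC)CC[C@H]1CCO[Si](c2ccccc2)(c2ccccc2)C(C)(C)C | intermediate
28 | (4S,7S)-4-{2-[(tert-butyldiphenylsilyl)oxy]ethyl}-7-[(1R,4Z)-1-hydroxy-4-methyl-3-oxonon-4-en-7-yn-1-yl]-7-methyl-3-methylideneoxepan-2-one | C=C1C(=O)O[C@](C)([C@H](O)CC(=O)/C(C)=C\CC#CC)CC[C@H]1CCO[Si](c2ccccc2)(c2ccccc2)C(C)(C)C | intermediate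
29 | (4S,7S)-7-[(1R,3R,4Z)-1-acetoxy-3-hydroxy-4-methylnon-4-en-7-yn-1-yl]-4-{2-[(tert-butyldiphenylsilyl)oxy]ethyl}-7-methyl-3-methylideneoxepan-2-one | C=C1C(=O)O[C@](C)([C@H](OC(C)=O)C[C@@H](O)/C(C)=C\CC#CC)CC[C@H]1CCO[Si](c2ccccc2)(c2ccccc2)C(C)(C)C | intermediate
30 | (4S,7S)-7-[(1R,3R,4Z)-1-acetoxy-3-hydroxy-4-methylnon-4-en-7-yn-1-yl]-4-(2-hydroxyethyl)-7-methyl-3-methylideneoxepan-2-one | C=C1C(=O)O[C@](C)([C@H](OC(C)=O)C[C@@H](O)/C(C)=C\CC#CC)CC[C@H]1CCO | intermediate
31 | 2-{(4S,7S)-7-[(1R,3R,4Z)-1-acetoxy-3-hydroxy-4-methylnon-4-en-7-yn-1-yl]-7-methyl-3-methylidene-2-oxooxepan-4-yl}acetaldehyde (seco-ynal) | C=C1C(=O)O[C@](C)([C@H](OC(C)=O)C[C@@H](O)/C(C)=C\CC#CC)CC[C@H]1CC=O | intermediate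
32 | 3-O-triethylsilyl ether of the target (1S,3R,4E,7Z,9R,11R,12S; not isolated) | C=C1C(=O)O[C@@]2(C)CC[C@H]1C[C@@H](O[Si](CC)(CC)CC)/C(C)=C/C/C=C(/C)[C@H](O)C[C@H]2OC(C)=O | intermediate
33 | (1S,3R,4E,7Z,9R,11R,12S)-11-acetoxy-3,9-dihydroxycembra-4,7,15(17)-trien-16,12-olide (CNP0183491.2) | C=C1C(=O)O[C@@]2(C)CC[C@H]1C[C@@H](O)/C(C)=C/C/C=C(/C)[C@H](O)C[C@H]2OC(C)=O | target

**Step count and risk**

Total steps: 21. Longest linear sequence: 18 (steps 1–12 and 16–21); steps 13–15 make the iodo-enyne 26 in a 3-step side branch.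

Stereocentre origin: C1 from (S)-limonene; C11 and C12 from the Shi epoxidation plus invertive lactonisation; C9 from the Evans–Tishchenko reduction; C3 from step 21. Olefin geometry: 7Z from step 13, 4E from the syn addition in step 21.

The three steps most likely to fail:

Step 21 (the proposed new macrocyclisation). The likeliest failure is insufficient ligand control of the aldehyde face, giving C3 epimers; the ligand enantiomer that leads to the 3R carbinol is assigned by a test reaction. Competing engagement of the α-methylene lactone by zerovalent nickel is a second concern. The fallback uses only known chemistry, sets out from ynal 31 and comes back to the route at target 33. The established achiral ynal macrocyclisation [Ni(cod)2, IMes·HCl, KOt-Bu, Et3SiH, THF, high dilution] closes the same C3–C4 bond with syn addition but without facial control, giving the C3-epimeric macrocyclic triethylsilyl ether F1. TBSOTf and 2,6-lutidine cap the C9 hydroxyl to give the bis-silyl ether F2. Pyridinium p-toluenesulfonate in MeOH/CH2Cl2 removes only the triethylsilyl group to give the C3-epimeric alcohol F3. Dess–Martin periodinane gives the macrocyclic enone F4. Corey–Bakshi–Shibata reduction with the (S)-methyl oxazaborolidine and BH3·SMe2 sets 3R under reagent control, giving the C9 silyl ether F5, and HF·pyridine then gives 33.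

Step 11 (7-exo epoxy-acid lactonisation). Possible failures are Meinwald rearrangement of the tertiary epoxide, capture of C12 by the C9 silyl ether oxygen (tetrahydrofuran formation), or loss of stereospecificity at C12. The fallback swaps invertive alkyl C–O formation for retentive acylation of a pre-formed tertiary alcohol; it sets out from epoxy acid 17 and comes back at lactone diol 19. Acid-catalysed hydrolysis (HClO4 cat., THF/H2O, 0 °C) opens the epoxide with water at the tertiary carbon with inversion to give the (11R,12S)-diol acid F6. TESCl and imidazole silylate the secondary C11 hydroxyl (the silyl ester is cleaved on work-up) to give the C11 triethylsilyl ether acid F7. Yamaguchi lactonisation (2,4,6-trichlorobenzoyl chloride, Et3N; then DMAP, toluene, 80 °C, high dilution) acylates the tertiary C12 hydroxyl to give the bis-silyl lactone F8. 10-Camphorsulfonic acid in MeOH/CH2Cl2 removes the triethylsilyl and primary TBS groups to give 19.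

Step 9 (allylic oxidation of the isopropenyl methyl). Possible failures are competing hydroxylation at the C1 methine or acid-induced opening of the epoxide. The fallback replaces the selenium ene reaction by chlorination and N-oxide oxidation; it sets out from epoxide 14 and comes back at enal 16. Ene-type chlorination with Ca(OCl)2 and CO2 (CH2Cl2/H2O, 0 °C) gives the allylic chloride F9, and Ganem oxidation with N-methylmorpholine N-oxide (MeCN, 40 °C) converts it to 16.

**Further compounds**

F1 | step 21 | C3-epimeric 3-O-triethylsilyl ether of the target (C9 hydroxyl free) | C=C1C(=O)O[C@@]2(C)CC[C@H]1CC(O[Si](CC)(CC)CC)/C(C)=C/C/C=C(/C)[C@H](O)C[C@H]2OC(C)=O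
F2 | step 21 | C3-epimeric 3-O-triethylsilyl 9-O-tert-butyldimethylsilyl ether of the target | C=C1C(=O)O[C@@]2(C)CC[C@H]1CC(O[Si](CC)(CC)CC)/C(C)=C/C/C=C(/C)[C@H](O[Si](C)(C)C(C)(C)C)C[C@H]2OC(C)=O
F3 | step 21 | C3-epimeric 9-O-tert-butyldimethylsilyl ether of the target (C3 hydroxyl free) | C=C1C(=O)O[C@@]2(C)CC[C@H]1CC(O)/C(C)=C/C/C=C(/C)[C@H](O[Si](C)(C)C(C)(C)C)C[C@H]2OC(C)=O
F4 | step 21 | 3-oxo macrocyclic enone, 9-O-tert-butyldimethylsilyl ether (1S,4E,7Z,9R,11R,12S) | C=C1C(=O)O[C@@]2(C)CC[C@H]1CC(=O)/C(C)=C/C/C=C(/C)[C@H](O[Si](C)(C)C(C)(C)C)C[C@H]2OC(C)=O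
F5 | step 21 | (3R)-9-O-tert-butyldimethylsilyl ether of the target | C=C1C(=O)O[C@@]2(C)CC[C@H]1C[C@@H](O)/C(C)=C/C/C=C(/C)[C@H](O[Si](C)(C)C(C)(C)C)C[C@H]2OC(C)=O
F6 | step 11 | (1S,11R,12S)-11,12-dihydroxy acrylic acid (17 with the epoxide hydrolysed to the anti diol) | CC(C)(C)[Si](C)(C)OCC[C@@H](O)[C@@](C)(O)CC[C@@H](CCO[Si](c1ccccc1)(c1ccccc1)C(C)(C)C)C(C(=O)O)=C
F7 | step 11 | C11 triethylsilyl ether of F6 (tertiary C12 hydroxyl free) | CC(C)(C)[Si](C)(C)OCC[C@@H](O[Si](CC)(CC)CC)[C@@](C)(O)CC[C@@H](CCO[Si](c1ccccc1)(c1ccccc1)C(C)(C)C)C(C(=O)O)=C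
F8 | step 11 | (4S,7S)-7-{(1R)-3-[(tert-butyldimethylsilyl)oxy]-1-[(triethylsilyl)oxy]propyl}-4-{2-[(tert-butyldiphenylsilyl)oxy]ethyl}-7-methyl-3-methylideneoxepan-2-one | C=C1C(=O)O[C@](C)([C@H](O[Si](CC)(CC)CC)CCO[Si](C)(C)C(C)(C)C)CC[C@H]1CCO[Si](c2ccccc2)(c2ccccc2)C(C)(C)C
F9 | step 9 | allylic chloride: 14 with the isopropenyl CH3 replaced by CH2Cl (1S,11R,12R) | CC(C)(C)[Si](C)(C)OCC[C@H]1O[C@]1(C)CC[C@@H](CCO[Si](c2ccccc2)(c2ccccc2)C(C)(C)C)C(CCl)=C
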